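**Plan**
- Retrosynthesis: first cut the CH2–ring B bond that ties butyrylfilicinic acid (ring A) to the aromatic trimer, then the three aryl–C(=O) bonds of the butyryl groups on rings B, C and D, then two C–C bonds of ring C itself (the carbon carrying the ring B arm to the C–O lying between the arms, and the carbon carrying the ring D arm to the next C–OH).
- Enabling feature: ring C is a phloroglucinol whose two CH2 arms sit on the ring carbons either side of one C–O, while its third carbon is a C–H (later C-butyryl); a 2-substituted 3-siloxycyclobutenone and a 1-siloxyalkyne map exactly onto this pattern.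
- Forward: rings B and D are carried from phloroglucinol and 2-methylphloroglucinol as tribenzyl ethers and homologated through arylacetic esters to siloxyalkynes; the ring B alkyne is converted with ketene into the cyclobutenone.
- Ring C is then created by the cyclobutenone–siloxyalkyne benzannulation; desilylation, hydrogenolysis and threefold C-butyrylation follow, and ring A is attached last through its Mannich base.
- Stereochemistry: the target has no stereocentre; the only stereocentres on the way (in 3, 11 and 17) are racemic and are erased.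

Key step: step 10

Assumption: ring A of the target is a β-triketone drawn as one enol tautomer; 25–28 are each treated as one compound whatever the tautomer.

**Step 1**
Reactants: 1 phloroglucinol
Product: 2 1,3,5-tris(benzyloxy)benzene
Conditions: BnBr (3.3 equiv), K2CO3, DMF, rt
Reagents that add atoms: benzyl bromide, BrCc1ccccc1
Why: Williamson ether synthesis on the three phenols, where a weak base in a dipolar aprotic solvent favours O- over C-benzylation and C-benzylated material is removed by crystallisation.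

**Step 2**
Reactants: 2 1,3,5-tris(benzyloxy)benzene
Product: 3 ethyl 2-hydroxy-2-[2,4,6-tris(benzyloxy)phenyl]acetate (racemic)
Conditions: ethyl glyoxylate (1.2 equiv, 50% in toluene), Yb(OTf)3 (10 mol %), CH2Cl2, 0 °C to rt
Reagents that add atoms: ethyl glyoxylate, CCOC(=O)C=O
Why: Friedel–Crafts hydroxyalkylation of a very electron-rich arene at one of its three equivalent C–H positions, the new stereocentre being racemic and removed in step 3.

**Step 3**
Reactants: 3 ethyl 2-hydroxy-2-[2,4,6-tris(benzyloxy)phenyl]acetate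
Product: 4 ethyl 2-[2,4,6-tris(benzyloxy)phenyl]acetate
Conditions: Et3SiH (3 equiv), CF3CO2H (5 equiv), CH2Cl2, 0 °C
Reagents that add atoms: none
Why: Ionic hydrogenation, in which the trialkoxyphenyl group stabilises the benzylic cation that the silane reduces, while aryl benzyl ethers and the ester should survive brief contact with dilute acid at 0 °C.

**Step 4**
Reactants: 4 ethyl 2-[2,4,6-tris(benzyloxy)phenyl]acetate
Product: 7 triisopropyl{3-[2,4,6-tris(benzyloxy)phenyl]prop-1-ynyloxy}silane, via lithium dibromoenolate 5 (not isolated), via lithium ynolate 6 (not isolated)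
Conditions: CH2Br2, lithium 2,2,6,6-tetramethylpiperidide, THF, −78 °C; LiN(SiMe3)2, −78 to −20 °C; n-BuLi, −78 °C to rt; i-Pr3SiCl, −78 °C to rt
Reagents that add atoms: dibromomethane, BrCBr; chlorotriisopropylsilane, CC(C)[Si](Cl)(C(C)C)C(C)C
Why: Kowalski ester homologation stopped at the ynolate, in which LiCHBr2 formed in the presence of the ester adds to it, the dibromoenolate 5 undergoes bromine–lithium exchange and 1,2-shift to 6, and the bulky silyl chloride traps 6 on oxygen.

**Step 5**
Reactants: 7 triisopropyl{3-[2,4,6-tris(benzyloxy)phenyl]prop-1-ynyloxy}silane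
Product: 8 3-(triisopropylsilyloxy)-2-[2,4,6-tris(benzyloxy)benzyl]cyclobut-2-en-1-one
Conditions: ketene (gas, excess, from pyrolysis of acetone in a ketene generator), CH2Cl2, 0 °C to rt
Reagents that add atoms: ketene, C=C=O
Why: Known [2+2] cycloaddition of ketene with a siloxyalkyne, in which the alkyne carbon remote from oxygen attacks the ketene carbonyl carbon and so fixes the 2-benzyl-3-siloxy pattern.

**Step 6**
Reactants: 9 2-methylphloroglucinol
Product: 10 1,3,5-tris(benzyloxy)-2-methylbenzene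
Conditions: BnBr (3.3 equiv), K2CO3, DMF, rt
Reagents that add atoms: benzyl bromide, BrCc1ccccc1
Why: Williamson ether synthesis as in step 1.

**Step 7**
Reactants: 10 1,3,5-tris(benzyloxy)-2-methylbenzene
Product: 11 ethyl 2-hydroxy-2-[2,4,6-tris(benzyloxy)-3-methylphenyl]acetate (racemic)
Conditions: ethyl glyoxylate (1.2 equiv, 50% in toluene), Yb(OTf)3 (10 mol %), CH2Cl2, 0 °C to rt
Reagents that add atoms: ethyl glyoxylate, CCOC(=O)C=O
Why: Friedel–Crafts hydroxyalkylation at one of the two equivalent free ring positions, giving a single regioisomer whose racemic stereocentre is removed in step 8.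

**Step 8**
Reactants: 11 ethyl 2-hydroxy-2-[2,4,6-tris(benzyloxy)-3-methylphenyl]acetate
Product: 12 ethyl 2-[2,4,6-tris(benzyloxy)-3-methylphenyl]acetate
Conditions: Et3SiH (3 equiv), CF3CO2H (5 equiv), CH2Cl2, 0 °C
Reagents that add atoms: none
Why: Ionic hydrogenation of the aryl-stabilised benzylic alcohol as in step 3.

**Step 9**
Reactants: 12 ethyl 2-[2,4,6-tris(benzyloxy)-3-methylphenyl]acetate
Product: 15 triisopropyl{3-[2,4,6-tris(benzyloxy)-3-methylphenyl]prop-1-ynyloxy}silane, via lithium dibromoenolate 13 (not isolated), via lithium ynolate 14 (not isolated)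
Conditions: CH2Br2, lithium 2,2,6,6-tetramethylpiperidide, THF, −78 °C; LiN(SiMe3)2, −78 to −20 °C; n-BuLi, −78 °C to rt; i-Pr3SiCl, −78 °C to rt
Reagents that add atoms: dibromomethane, BrCBr; chlorotriisopropylsilane, CC(C)[Si](Cl)(C(C)C)C(C)C
Why: Kowalski ester homologation to the ynolate with O-silylation, as in step 4.

**Step 10**
Reactants: 8 3-(triisopropylsilyloxy)-2-[2,4,6-tris(benzyloxy)benzyl]cyclobut-2-en-1-one; 15 triisopropyl{3-[2,4,6-tris(benzyloxy)-3-methylphenyl]prop-1-ynyloxy}silane
Product: 20 3,5-bis(triisopropylsilyloxy)-4-[2,4,6-tris(benzyloxy)benzyl]-2-[2,4,6-tris(benzyloxy)-3-methylbenzyl]phenol, via vinylketene 16 (not isolated), via 4-vinylcyclobutenone 17 (not isolated), via dienylketene 18 (not isolated), via cyclohexadienone 19 (not isolated)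
Conditions: 15 (1.3 equiv), degassed toluene, 110 °C, sealed tube
Reagents that add atoms: none
Why: Proposed new method: thermal 4π-electrocyclic opening of 8 should give siloxyvinylketene 16, whose ketene C=C is taken up in a [2+2] cycloaddition by the electron-rich ynol ether 15 to give 17, which opens again to dienylketene 18 and closes to 19 before tautomerising to phenol 20; the closest known reaction type is the Danheiser benzannulation of 3-alkylcyclobutenones with siloxyalkynes, which has not been shown for a cyclobutenone carrying a 3-siloxy group. Ring C is closed by a thermal disrotatory 6π-electrocyclisation of 18 (the four-membered ring of 17, formed by ketene–alkyne [2+2] cycloaddition, is only transient), and the two new skeletal bonds join the alkyne carbon bearing the ring D arm to the former carbonyl carbon and the siloxy-bearing alkyne carbon to the carbon bearing the ring B arm. No stereocentre is created in 20, and the quaternary centre of 17 is racemic and disappears on ring opening. The selectivity needed is regiochemical: the alkyne carbon remote from oxygen is the nucleophilic terminus and bonds to the electrophilic ketene carbon, so the three oxygens end up 1,3,5, both arms flank the alkyne-derived oxygen, and one C–H is left next to the free OH. The 3-siloxy group makes 8 a vinylogous silyl ester and may slow ring opening, so the step is run at 110 °C with robust triisopropylsilyl groups, and any silyl migration to the free phenol is harmless because step 11 removes all silyl groups.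

**Step 11**
Reactants: 20 3,5-bis(triisopropylsilyloxy)-4-[2,4,6-tris(benzyloxy)benzyl]-2-[2,4,6-tris(benzyloxy)-3-methylbenzyl]phenol
Product: 21 2-[2,4,6-tris(benzyloxy)benzyl]-4-[2,4,6-tris(benzyloxy)-3-methylbenzyl]benzene-1,3,5-triol
Conditions: Bu4NF (2.5 equiv), AcOH (2.5 equiv), THF, 0 °C, argon
Reagents that add atoms: none
Why: Fluoride cleavage of aryl silyl ethers, buffered with acetic acid so that the air-sensitive phloroglucinol is not left as its phenoxide.

**Step 12**
Reactants: 21 2-[2,4,6-tris(benzyloxy)benzyl]-4-[2,4,6-tris(benzyloxy)-3-methylbenzyl]benzene-1,3,5-triol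
Product: 22 2-[(2,4,6-trihydroxyphenyl)methyl]-4-[(2,4,6-trihydroxy-3-methylphenyl)methyl]benzene-1,3,5-triol
Conditions: H2 (1 atm), 10% Pd/C, EtOAc–MeOH, rt
Reagents that add atoms: none
Why: Catalytic hydrogenolysis of six aryl benzyl ethers, to which the diarylmethane C–C bonds are inert; the product is used at once under argon.

**Step 13**
Reactants: 22 2-[(2,4,6-trihydroxyphenyl)methyl]-4-[(2,4,6-trihydroxy-3-methylphenyl)methyl]benzene-1,3,5-triol
Product: 23 1-[3-({3-butanoyl-5-[(3-butanoyl-2,4,6-trihydroxy-5-methylphenyl)methyl]-2,4,6-trihydroxyphenyl}methyl)-2,4,6-trihydroxyphenyl]butan-1-one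
Conditions: butanoyl chloride (3.3 equiv), AlCl3 (12 equiv), PhNO2–CH2Cl2, 0 °C to rt; aq. HCl
Reagents that add atoms: butanoyl chloride, CCCC(Cl)=O
Why: Friedel–Crafts acylation of phloroglucinol rings at C–H positions flanked by two OH groups, where the first acyl group deactivates its ring so that rings C and D (one free C–H each) and ring B (two equivalent C–H) should each be acylated once.

**Step 14**
Reactants: 1 phloroglucinol
Product: 24 1-(2,4,6-trihydroxyphenyl)butan-1-one
Conditions: butanoyl chloride (1.0 equiv), AlCl3 (4 equiv), PhNO2–CH2Cl2, rt; aq. HCl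
Reagents that add atoms: butanoyl chloride, CCCC(Cl)=O
Why: Friedel–Crafts monoacylation of phloroglucinol, self-limiting because the acyl group deactivates the ring.

**Step 15**
Reactants: 24 1-(2,4,6-trihydroxyphenyl)butan-1-one
Product: 25 2-butanoyl-3,5-dihydroxy-4,4-dimethylcyclohexa-2,5-dien-1-one (butyrylfilicinic acid)
Conditions: NaOMe (3 equiv), MeI (2.2 equiv), MeOH, 0 °C to rt
Reagents that add atoms: iodomethane, CI
Why: Dearomatising geminal C-methylation of the acylphloroglucinol polyanion, a known route to acylfilicinic acids, in which the acidic triketone product persists as a weakly nucleophilic enolate and so resists further methylation.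

**Step 16**
Reactants: 25 2-butanoyl-3,5-dihydroxy-4,4-dimethylcyclohexa-2,5-dien-1-one
Product: 26 2-butanoyl-6-[(dimethylamino)methyl]-3,5-dihydroxy-4,4-dimethylcyclohexa-2,5-dien-1-one
Conditions: CH2=NMe2+ I− (Eschenmoser's salt, 1.1 equiv), Et3N (1.1 equiv), CH2Cl2, 0 °C to rt; used crude
Reagents that add atoms: N,N-dimethylmethyleneiminium iodide, C=[N+](C)C.[I-]
Why: Mannich aminomethylation with a preformed iminium salt at the only free enolic carbon (C6) of the triketone, avoiding free formaldehyde and hence the symmetrical methylene-bridged dimer.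

**Step 17**
Reactants: 23 tris-butyryl ring B–C–D trimer; 26 2-butanoyl-6-[(dimethylamino)methyl]-3,5-dihydroxy-4,4-dimethylcyclohexa-2,5-dien-1-one
Product: 28 CNP0246352.0 (ring A–B–C–D tetramer; target), via methylene trione 27 (not isolated)
Conditions: 26 (1.5 equiv), 1,4-dioxane, 80 °C, argon; dilute aq. HCl work-up
Reagents that add atoms: none
Why: Retro-Mannich loss of dimethylamine from 26 gives the exo-methylene triketone 27 (an ortho-quinone methide equivalent), which is attacked in a conjugate addition by the single remaining nucleophilic C–H of ring B in 23, followed by re-aromatisation, so only the unsymmetrical CH2 link can form.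

**Compound list**
1 | phloroglucinol (benzene-1,3,5-triol) | Oc1cc(O)cc(O)c1 | starting material
2 | 1,3,5-tris(benzyloxy)benzene | c1ccc(COc2cc(OCc3ccccc3)cc(OCc3ccccc3)c2)cc1 | intermediate
3 | ethyl 2-hydroxy-2-[2,4,6-tris(benzyloxy)phenyl]acetate (racemic) | CCOC(=O)C(O)c1c(OCc2ccccc2)cc(OCc2ccccc2)cc1OCc1ccccc1 | intermediate
4 | ethyl 2-[2,4,6-tris(benzyloxy)phenyl]acetate | CCOC(=O)Cc1c(OCc2ccccc2)cc(OCc2ccccc2)cc1OCc1ccccc1 | intermediate
5 | lithium 1,1-dibromo-3-[2,4,6-tris(benzyloxy)phenyl]prop-1-en-2-olate | [Li+].[O-]C(Cc1c(OCc2ccccc2)cc(OCc2ccccc2)cc1OCc1ccccc1)=C(Br)Br | intermediate (not isolated)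
6 | lithium 3-[2,4,6-tris(benzyloxy)phenyl]prop-1-yn-1-olate | [Li+].[O-]C#CCc1c(OCc2ccccc2)cc(OCc2ccccc2)cc1OCc1ccccc1 | intermediate (not isolated)
7 | triisopropyl{3-[2,4,6-tris(benzyloxy)phenyl]prop-1-ynyloxy}silane | CC(C)[Si](OC#CCc1c(OCc2ccccc2)cc(OCc2ccccc2)cc1OCc1ccccc1)(C(C)C)C(C)C | intermediate
8 | 3-(triisopropylsilyloxy)-2-[2,4,6-tris(benzyloxy)benzyl]cyclobut-2-en-1-one | O=C1CC(O[Si](C(C)C)(C(C)C)C(C)C)=C1Cc1c(OCc2ccccc2)cc(OCc2ccccc2)cc1OCc1ccccc1 | intermediate
9 | 2-methylphloroglucinol (2-methylbenzene-1,3,5-triol) | Cc1c(O)cc(O)cc1O | starting material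
10 | 1,3,5-tris(benzyloxy)-2-methylbenzene | Cc1c(OCc2ccccc2)cc(OCc2ccccc2)cc1OCc1ccccc1 | intermediate
11 | ethyl 2-hydroxy-2-[2,4,6-tris(benzyloxy)-3-methylphenyl]acetate (racemic) | CCOC(=O)C(O)c1c(OCc2ccccc2)c(C)c(OCc2ccccc2)cc1OCc1ccccc1 | intermediate
12 | ethyl 2-[2,4,6-tris(benzyloxy)-3-methylphenyl]acetate | CCOC(=O)Cc1c(OCc2ccccc2)c(C)c(OCc2ccccc2)cc1OCc1ccccc1 | intermediate
13 | lithium 1,1-dibromo-3-[2,4,6-tris(benzyloxy)-3-methylphenyl]prop-1-en-2-olate | [Li+].[O-]C(Cc1c(OCc2ccccc2)c(C)c(OCc2ccccc2)cc1OCc1ccccc1)=C(Br)Br | intermediate (not isolated)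
14 | lithium 3-[2,4,6-tris(benzyloxy)-3-methylphenyl]prop-1-yn-1-olate | [Li+].[O-]C#CCc1c(OCc2ccccc2)c(C)c(OCc2ccccc2)cc1OCc1ccccc1 | intermediate (not isolated)
15 | triisopropyl{3-[2,4,6-tris(benzyloxy)-3-methylphenyl]prop-1-ynyloxy}silane | CC(C)[Si](OC#CCc1c(OCc2ccccc2)c(C)c(OCc2ccccc2)cc1OCc1ccccc1)(C(C)C)C(C)C | intermediate
16 | 3-(triisopropylsilyloxy)-2-[2,4,6-tris(benzyloxy)benzyl]buta-1,3-dien-1-one | O=C=C(Cc1c(OCc2ccccc2)cc(OCc2ccccc2)cc1OCc1ccccc1)C(=C)O[Si](C(C)C)(C(C)C)C(C)C | intermediate (not isolated)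
17 | 3-(triisopropylsilyloxy)-4-[1-(triisopropylsilyloxy)ethenyl]-4-[2,4,6-tris(benzyloxy)benzyl]-2-[2,4,6-tris(benzyloxy)-3-methylbenzyl]cyclobut-2-en-1-one (racemic) | O=C1C(Cc2c(OCc3ccccc3)c(C)c(OCc3ccccc3)cc2OCc2ccccc2)=C(O[Si](C(C)C)(C(C)C)C(C)C)C1(Cc1c(OCc2ccccc2)cc(OCc2ccccc2)cc1OCc1ccccc1)C(=C)O[Si](C(C)C)(C(C)C)C(C)C | intermediate (not isolated)
18 | (3E)-3,5-bis(triisopropylsilyloxy)-4-[2,4,6-tris(benzyloxy)benzyl]-2-[2,4,6-tris(benzyloxy)-3-methylbenzyl]hexa-1,3,5-trien-1-one (ketene carbon chain and vinyl group cis on the central double bond) | O=C=C(Cc1c(OCc2ccccc2)c(C)c(OCc2ccccc2)cc1OCc1ccccc1)/C(O[Si](C(C)C)(C(C)C)C(C)C)=C(Cc1c(OCc2ccccc2)cc(OCc2ccccc2)cc1OCc1ccccc1)\C(=C)O[Si](C(C)C)(C(C)C)C(C)C | intermediate (not isolated)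
19 | 3,5-bis(triisopropylsilyloxy)-4-[2,4,6-tris(benzyloxy)benzyl]-2-[2,4,6-tris(benzyloxy)-3-methylbenzyl]cyclohexa-2,4-dien-1-one | O=C1CC(O[Si](C(C)C)(C(C)C)C(C)C)=C(Cc2c(OCc3ccccc3)cc(OCc3ccccc3)cc2OCc2ccccc2)C(O[Si](C(C)C)(C(C)C)C(C)C)=C1Cc1c(OCc2ccccc2)c(C)c(OCc2ccccc2)cc1OCc1ccccc1 | intermediate (not isolated)
20 | 3,5-bis(triisopropylsilyloxy)-4-[2,4,6-tris(benzyloxy)benzyl]-2-[2,4,6-tris(benzyloxy)-3-methylbenzyl]phenol | Oc1cc(O[Si](C(C)C)(C(C)C)C(C)C)c(Cc2c(OCc3ccccc3)cc(OCc3ccccc3)cc2OCc2ccccc2)c(O[Si](C(C)C)(C(C)C)C(C)C)c1Cc1c(OCc2ccccc2)c(C)c(OCc2ccccc2)cc1OCc1ccccc1 | intermediate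
21 | 2-[2,4,6-tris(benzyloxy)benzyl]-4-[2,4,6-tris(benzyloxy)-3-methylbenzyl]benzene-1,3,5-triol | Oc1cc(O)c(Cc2c(OCc3ccccc3)cc(OCc3ccccc3)cc2OCc2ccccc2)c(O)c1Cc1c(OCc2ccccc2)c(C)c(OCc2ccccc2)cc1OCc1ccccc1 | intermediate
22 | 2-[(2,4,6-trihydroxyphenyl)methyl]-4-[(2,4,6-trihydroxy-3-methylphenyl)methyl]benzene-1,3,5-triol | Oc1cc(O)c(Cc2c(O)cc(O)cc2O)c(O)c1Cc1c(O)c(C)c(O)cc1O | intermediate
23 | 1-[3-({3-butanoyl-5-[(3-butanoyl-2,4,6-trihydroxy-5-methylphenyl)methyl]-2,4,6-trihydroxyphenyl}methyl)-2,4,6-trihydroxyphenyl]butan-1-one (tris-butyryl ring B–C–D trimer) | CCCC(=O)c1c(O)cc(O)c(Cc2c(O)c(Cc3c(O)c(C)c(O)c(C(=O)CCC)c3O)c(O)c(C(=O)CCC)c2O)c1O | intermediate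
24 | 1-(2,4,6-trihydroxyphenyl)butan-1-one | CCCC(=O)c1c(O)cc(O)cc1O | intermediate
25 | 2-butanoyl-3,5-dihydroxy-4,4-dimethylcyclohexa-2,5-dien-1-one (butyrylfilicinic acid) | CCCC(=O)C1=C(O)C(C)(C)C(O)=CC1=O | intermediate
26 | 2-butanoyl-6-[(dimethylamino)methyl]-3,5-dihydroxy-4,4-dimethylcyclohexa-2,5-dien-1-one | CCCC(=O)C1=C(O)C(C)(C)C(O)=C(CN(C)C)C1=O | intermediate
27 | 2-butanoyl-3-hydroxy-4,4-dimethyl-6-methylidenecyclohex-2-ene-1,5-dione | CCCC(=O)C1=C(O)C(C)(C)C(=O)C(=C)C1=O | intermediate (not isolated)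
28 | CNP0246352.0: 2-butanoyl-6-{[3-butanoyl-5-({3-butanoyl-5-[(3-butanoyl-2,4,6-trihydroxy-5-methylphenyl)methyl]-2,4,6-trihydroxyphenyl}methyl)-2,4,6-trihydroxyphenyl]methyl}-3,5-dihydroxy-4,4-dimethylcyclohexa-2,5-dien-1-one (no stereocentre) | CCCC(=O)C1=C(O)C(C)(C)C(O)=C(Cc2c(O)c(Cc3c(O)c(Cc4c(O)c(C)c(O)c(C(=O)CCC)c4O)c(O)c(C(=O)CCC)c3O)c(O)c(C(=O)CCC)c2O)C1=O | target

**Step count**
Total: 17 steps. Longest linear sequence: 10 steps (steps 1–5, 10–13, 17).

**Steps most likely to fail**

Step 10. The donor-stabilised four-membered ring of 8 may not open below the temperature at which ynol ether 15 undergoes a 1,3-silyl shift to a silylketene, so that no vinylketene is intercepted. The fallback uses known chemistry and makes the methylene links one at a time instead of building ring C. It sets out from 9 and 24. Friedel–Crafts butyrylation of 9 (butanoyl chloride, AlCl3) should give 1-(2,4,6-trihydroxy-3-methylphenyl)butan-1-one F1. Aminomethylation of its only free ring position with Eschenmoser's salt should give 1-{3-[(dimethylamino)methyl]-2,4,6-trihydroxy-5-methylphenyl}butan-1-one F2. Heating F2 with an excess of 24 in dioxane should give the ring D–ring C dimer 1-{3-[(3-butanoyl-2,4,6-trihydroxy-5-methylphenyl)methyl]-2,4,6-trihydroxyphenyl}butan-1-one F3 by the same quinone-methide trapping as in step 17. A second aminomethylation at the one free position of its ring C should give 1-{3-[(3-butanoyl-2,4,6-trihydroxy-5-methylphenyl)methyl]-5-[(dimethylamino)methyl]-2,4,6-trihydroxyphenyl}butan-1-one F4. Heating F4 with an excess of 24 should deliver 23, where the route is rejoined before step 17.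

Step 13. The Lewis acid and the HCl set free may protonate the phloroglucinol rings at the bridge-bearing carbons, cleaving and redistributing the diarylmethane links, and a second acyl group may enter ring B or stay on oxygen. The fallback changes the electrophile from an acylium complex to a nitrilium ion (Houben–Hoesch reaction). It sets out from 22: butyronitrile, ZnCl2 and dry HCl in Et2O at 0 °C should precipitate the tris(ketiminium) trichloride of 23 F5. Each ring is switched off after one C-acylation and O-acylation is excluded. Brief hydrolysis in hot water should return the route at 23.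

Step 4. The carbenoid LiCHBr2 or the amide base may deprotonate the acidic arylacetate CH2 instead of adding to the ester carbonyl, and excess n-BuLi may lithiate benzylic ether positions on warming. The fallback makes the ynolate by oxidation of an acetylide instead of by carbenoid rearrangement. It sets out from 4: reduction with i-Bu2AlH in CH2Cl2 at −78 °C should give 2-[2,4,6-tris(benzyloxy)phenyl]acetaldehyde F6. Ohira–Bestmann homologation (dimethyl (1-diazo-2-oxopropyl)phosphonate, K2CO3, MeOH) should give 1,3,5-tris(benzyloxy)-2-(prop-2-yn-1-yl)benzene F7. Deprotonation with n-BuLi (1 equiv, THF, −78 °C), oxidation of the acetylide with lithium tert-butyl peroxide (from t-BuOOH and LiN(SiMe3)2) and trapping with i-Pr3SiCl should return the route at 7.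

**Further compounds**
F1 | step 10 | 1-(2,4,6-trihydroxy-3-methylphenyl)butan-1-one | CCCC(=O)c1c(O)cc(O)c(C)c1O
F2 | step 10 | 1-{3-[(dimethylamino)methyl]-2,4,6-trihydroxy-5-methylphenyl}butan-1-one | CCCC(=O)c1c(O)c(CN(C)C)c(O)c(C)c1O
F3 | step 10 | 1-{3-[(3-butanoyl-2,4,6-trihydroxy-5-methylphenyl)methyl]-2,4,6-trihydroxyphenyl}butan-1-one | CCCC(=O)c1c(O)cc(O)c(Cc2c(O)c(C)c(O)c(C(=O)CCC)c2O)c1O
F4 | step 10 | 1-{3-[(3-butanoyl-2,4,6-trihydroxy-5-methylphenyl)methyl]-5-[(dimethylamino)methyl]-2,4,6-trihydroxyphenyl}butan-1-one | CCCC(=O)c1c(O)c(CN(C)C)c(O)c(Cc2c(O)c(C)c(O)c(C(=O)CCC)c2O)c1O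
F5 | step 13 | tris(ketiminium) trichloride of 23 (each butanoyl C=O replaced by C=NH2+ Cl−) | CCCC(=[NH2+])c1c(O)cc(O)c(Cc2c(O)c(Cc3c(O)c(C)c(O)c(C(=[NH2+])CCC)c3O)c(O)c(C(=[NH2+])CCC)c2O)c1O.[Cl-].[Cl-].[Cl-]
F6 | step 4 | 2-[2,4,6-tris(benzyloxy)phenyl]acetaldehyde | O=CCc1c(OCc2ccccc2)cc(OCc2ccccc2)cc1OCc1ccccc1
F7 | step 4 | 1,3,5-tris(benzyloxy)-2-(prop-2-yn-1-yl)benzene | C#CCc1c(OCc2ccccc2)cc(OCc2ccccc2)cc1OCc1ccccc1
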